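**Plan**

- Retrosynthesis: the N–CH3 bond and the two O–CH3 bonds are cut first; ring C is then taken apart in one move at C4–C4a, O1–C8a and O1–C2, which leaves a ring A aryne and 3-phenylpropiolic acid.
- Feature used: C4a and C8a are neighbours on ring A, C4a carrying the acyl carbon C4 and C8a carrying O1, with the C5 oxygen next to C4a and only hydrogen on C8 next to C8a. This is the pattern a 3-alkoxyaryne gives when an oxygen nucleophile adds at its distal carbon and an acyl group lands beside the alkoxy group.
- The aryne precursor (an ortho-silylaryl triflate) goes back to an ortho-bromophenol; the piperidine is cut at N1–C6 (N-alkylation) and C2–C3 (addition to an aryl N-sulfinyl aldimine), back to 4-hydroxy-2,6-dimethoxybenzaldehyde.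
- Forward: ring A is bought and brominated, the piperidine ring is built on it (steps 3–5), the silyl triflate is installed (step 7), ring C is closed (step 8), then N-methylation and O-demethylation follow.
- Stereochemistry: the single stereocentre (piperidine C2, R) is set in step 4 by the (S)-tert-butanesulfinyl auxiliary and is not made planar afterwards.

Key step: step 8

Assumption: the sense of induction in step 4 is taken from the magnesium-chelated chair model for N-tert-butanesulfinyl aldimines in a non-coordinating solvent; the configuration is to be confirmed on 11, and the enantiomeric auxiliary is the remedy should the ortho methoxy groups invert it.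

**Route**

Step 1
Reactants: 1 4-hydroxy-2,6-dimethoxybenzaldehyde
Product: 2 3-bromo-4-hydroxy-2,6-dimethoxybenzaldehyde
Conditions: NBS (1.0 equiv), MeCN, 0 °C
Reagents that add atoms: N-bromosuccinimide, O=C1CCC(=O)N1Br
Why: Electrophilic aromatic bromination, in which the free phenol directs NBS to C3 (one of two equivalent positions ortho to OH) and the formyl group damps the ring enough for one equivalent at 0 °C to stop at the monobromide.

Step 2
Reactants: 2 3-bromo-4-hydroxy-2,6-dimethoxybenzaldehyde
Product: 3 3-bromo-2,6-dimethoxy-4-(methoxymethoxy)benzaldehyde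
Conditions: MOMCl, i-Pr2NEt, CH2Cl2, 0 °C to rt
Reagents that add atoms: chloromethyl methyl ether, COCCl
Why: O-Alkylation of the acidic bromophenol with an α-chloro ether (acetal protection); the methoxymethyl ether should survive the titanium alkoxide, Grignard and hydride-base steps and leave later in the same acid treatment that removes the sulfinyl group.

Step 3
Reactants: 3 3-bromo-2,6-dimethoxy-4-(methoxymethoxy)benzaldehyde; 4 (S)-2-methylpropane-2-sulfinamide
Product: 5 (S,E)-N-{[3-bromo-2,6-dimethoxy-4-(methoxymethoxy)phenyl]methylidene}-2-methylpropane-2-sulfinamide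
Conditions: Ti(OEt)4 (2 equiv), THF, 65 °C
Reagents that add atoms: none
Why: Condensation of an aldehyde with tert-butanesulfinamide (N-sulfinyl imine formation), in which Ti(OEt)4 activates the hindered, electron-rich carbonyl and binds the water formed, giving the E-aldimine without touching the sulfur stereocentre.

Step 4
Reactants: 5 (S,E)-N-{[3-bromo-2,6-dimethoxy-4-(methoxymethoxy)phenyl]methylidene}-2-methylpropane-2-sulfinamide; 6 1-bromo-4-chlorobutane
Product: 8 (S)-N-{(1R)-1-[3-bromo-2,6-dimethoxy-4-(methoxymethoxy)phenyl]-5-chloropentyl}-2-methylpropane-2-sulfinamide, via 4-chlorobutylmagnesium bromide 7 (not isolated)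
Conditions: 6, Mg, Et2O, 20 °C; then 5, CH2Cl2, −48 °C to rt; aq. NH4Cl
Reagents that add atoms: none
Why: Diastereoselective 1,2-addition of a Grignard reagent to an N-tert-butanesulfinyl aldimine: in CH2Cl2 magnesium bound to the sulfinyl oxygen should deliver the alkyl group through a six-membered chair with tert-butyl equatorial, which for the (S)-sulfinyl E-aldimine makes the benzylic carbon R, and the minor diastereomer is removable by chromatography at this stage.

Step 5
Reactants: 8 (S)-N-{(1R)-1-[3-bromo-2,6-dimethoxy-4-(methoxymethoxy)phenyl]-5-chloropentyl}-2-methylpropane-2-sulfinamide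
Product: 9 (2R)-2-[3-bromo-2,6-dimethoxy-4-(methoxymethoxy)phenyl]-1-[(S)-2-methylpropane-2-sulfinyl]piperidine
Conditions: NaH, DMF, 0 °C to rt
Reagents that add atoms: none
Why: Intramolecular N-alkylation (6-exo-tet SN2) of the sodium sulfinamide by the primary chloride closes the piperidine without involving the stereocentre, the aryl bromide or the acetal.

Step 6
Reactants: 9 (2R)-2-[3-bromo-2,6-dimethoxy-4-(methoxymethoxy)phenyl]-1-[(S)-2-methylpropane-2-sulfinyl]piperidine
Product: 11 tert-butyl (2R)-2-(3-bromo-4-hydroxy-2,6-dimethoxyphenyl)piperidine-1-carboxylate, via aminophenol hydrochloride 10 (not isolated)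
Conditions: HCl (4 M in dioxane), MeOH, rt to 40 °C; evaporate; Boc2O, NaHCO3, THF/H2O, rt
Reagents that add atoms: di-tert-butyl dicarbonate, CC(C)(C)OC(=O)OC(=O)OC(C)(C)C
Why: Acid methanolysis cleaves the N–S bond of the sulfinamide and the methoxymethyl acetal together while the protonated benzylic amine resists ionisation, and the liberated secondary amine is then acylated by Boc2O (carbamate formation) under bicarbonate conditions that leave the phenol free.

Step 7
Reactants: 11 tert-butyl (2R)-2-(3-bromo-4-hydroxy-2,6-dimethoxyphenyl)piperidine-1-carboxylate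
Product: 14 tert-butyl (2R)-2-[2,6-dimethoxy-4-(trifluoromethanesulfonyloxy)-3-(trimethylsilyl)phenyl]piperidine-1-carboxylate, via trimethylsilyl ether 12 (not isolated), via lithium silylphenoxide 13 (not isolated)
Conditions: (Me3Si)2NH, THF, 65 °C; evaporate; n-BuLi (1.1 equiv), THF, −100 to −80 °C; Tf2O, −100 to −80 °C; cold aq. NaHCO3
Reagents that add atoms: hexamethyldisilazane, C[Si](C)(C)N[Si](C)(C)C; trifluoromethanesulfonic anhydride, O=S(=O)(OS(=O)(=O)C(F)(F)F)C(F)(F)F
Why: One-pot O-silylation, bromine–lithium exchange, retro-Brook (1,3 O-to-C) silyl migration and O-triflation of the lithium phenoxide, the standard way to ortho-silylaryl triflates; at −100 °C exchange is much faster than attack of n-BuLi on the carbamate or removal of the benzylic proton, so the C2 centre should be kept.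

Step 8
Reactants: 14 tert-butyl (2R)-2-[2,6-dimethoxy-4-(trifluoromethanesulfonyloxy)-3-(trimethylsilyl)phenyl]piperidine-1-carboxylate; 15 3-phenylpropiolic acid
Product: 18 tert-butyl (2R)-2-(5,7-dimethoxy-4-oxo-2-phenyl-4H-chromen-6-yl)piperidine-1-carboxylate, via aryne 16 (not isolated), via cesium ynone phenoxide 17 (not isolated)
Conditions: 15 (1.5 equiv), CsF (4 equiv), THF, 125 °C, sealed tube
Reagents that add atoms: none
Why: Fluoride removes the silyl group from C4a and triflate leaves C8a, giving aryne 16; the cesium carboxylate of 15 adds through oxygen to C8a, the aryl anion left at C4a attacks the acyl carbon of the new aryl ester, and the strained four-membered alkoxide opens so that the acyl group ends on C4a and the former acid oxygen becomes the C8a phenoxide 17. This is the fluoride-induced insertion of arynes into the acyl–oxygen bond of carboxylic acids, a known reaction that with arylpropiolic acids carries on to flavones. Ring C then closes by 6-endo-dig conjugate addition of the C8a phenoxide to the ynone (O1–C2 bond), which should be preferred over 5-exo closure in an aprotic medium with a cesium counter-ion, and protonation at C3 by the bifluoride formed from the acid completes the chromone. No stereocentre is formed, and the piperidine C2 centre, which is neither acidic nor exposed to acid here, is carried through unchanged. The regioselectivity the step needs comes from the C5 methoxy group beside C4a: its inductive pull and the aryne distortion it causes send the oxygen nucleophile to the distal, unhindered C8a (flanked only by C8–H) and stabilise the carbanion developing at C4a, while the C7 methoxy group is too remote to compete. The carbamate keeps nitrogen from adding to the aryne, and the acid is used in excess over 14 to make up for decarboxylation.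

Step 9
Reactants: 18 tert-butyl (2R)-2-(5,7-dimethoxy-4-oxo-2-phenyl-4H-chromen-6-yl)piperidine-1-carboxylate
Product: 19 5,7-dimethoxy-2-phenyl-6-[(2R)-piperidin-2-yl]-4H-chromen-4-one
Conditions: TFA, CH2Cl2, 0 °C to rt; aq. NaHCO3
Reagents that add atoms: none
Why: Acidolysis of the tert-butyl carbamate (Boc removal) by loss of the tert-butyl cation; the chromone and the methyl ethers are inert to TFA, and the C4 carbonyl now on ring A disfavours ionisation of the benzylic C–N bond.

Step 10
Reactants: 19 5,7-dimethoxy-2-phenyl-6-[(2R)-piperidin-2-yl]-4H-chromen-4-one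
Product: 21 5,7-dimethoxy-6-[(2R)-1-methylpiperidin-2-yl]-2-phenyl-4H-chromen-4-one, via methyleneiminium ion 20 (not isolated)
Conditions: aq. HCHO, NaBH(OAc)3, AcOH, ClCH2CH2Cl, rt
Reagents that add atoms: formaldehyde, C=O
Why: Reductive amination, in which formaldehyde gives the iminium ion 20 that NaBH(OAc)3 reduces much faster than the chromone carbonyl, while the methyl ethers still in place keep C8 from reacting with formaldehyde.

Step 11
Reactants: 21 5,7-dimethoxy-6-[(2R)-1-methylpiperidin-2-yl]-2-phenyl-4H-chromen-4-one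
Product: 22 5,7-dihydroxy-6-[(2R)-1-methylpiperidin-2-yl]-2-phenyl-4H-chromen-4-one
Conditions: BBr3 (8 equiv), CH2Cl2, −78 °C to rt; MeOH; aq. NaHCO3
Reagents that add atoms: none
Why: Lewis acid cleavage of aryl methyl ethers (BBr3 demethylation), with the C5 ether assisted by chelation to the C4 carbonyl and excess reagent allowing for boron bound by the amine and carbonyl; keeping the mixture at or below room temperature and the work-up brief and near neutral should guard the benzylic amine centre against reversible retro-Mannich opening once both flanking phenols are free.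

**Compound list**

1 | 4-hydroxy-2,6-dimethoxybenzaldehyde | COc1cc(O)cc(OC)c1C=O | starting material
2 | 3-bromo-4-hydroxy-2,6-dimethoxybenzaldehyde | COc1cc(O)c(Br)c(OC)c1C=O | intermediate
3 | 3-bromo-2,6-dimethoxy-4-(methoxymethoxy)benzaldehyde | COCOc1cc(OC)c(C=O)c(OC)c1Br | intermediate
4 | (S)-2-methylpropane-2-sulfinamide | CC(C)(C)[S@](=O)N | starting material
5 | (S,E)-N-{[3-bromo-2,6-dimethoxy-4-(methoxymethoxy)phenyl]methylidene}-2-methylpropane-2-sulfinamide | CC(C)(C)[S@](=O)/N=C/c1c(OC)cc(OCOC)c(Br)c1OC | intermediate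
6 | 1-bromo-4-chlorobutane | ClCCCCBr | starting material
7 | 4-chlorobutylmagnesium bromide | ClCCCC[Mg]Br | intermediate
8 | (S)-N-{(1R)-1-[3-bromo-2,6-dimethoxy-4-(methoxymethoxy)phenyl]-5-chloropentyl}-2-methylpropane-2-sulfinamide | CC(C)(C)[S@](=O)N[C@H](CCCCCl)c1c(OC)cc(OCOC)c(Br)c1OC | intermediate
9 | (2R)-2-[3-bromo-2,6-dimethoxy-4-(methoxymethoxy)phenyl]-1-[(S)-2-methylpropane-2-sulfinyl]piperidine | CC(C)(C)[S@](=O)N1CCCC[C@@H]1c1c(OC)cc(OCOC)c(Br)c1OC | intermediate
10 | 2-bromo-3,5-dimethoxy-4-[(2R)-piperidin-2-yl]phenol hydrochloride | Cl.N1CCCC[C@@H]1c1c(OC)cc(O)c(Br)c1OC | intermediate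
11 | tert-butyl (2R)-2-(3-bromo-4-hydroxy-2,6-dimethoxyphenyl)piperidine-1-carboxylate | CC(C)(C)OC(=O)N1CCCC[C@@H]1c1c(OC)cc(O)c(Br)c1OC | intermediate
12 | tert-butyl (2R)-2-[3-bromo-2,6-dimethoxy-4-(trimethylsilyloxy)phenyl]piperidine-1-carboxylate | CC(C)(C)OC(=O)N1CCCC[C@@H]1c1c(OC)cc(O[Si](C)(C)C)c(Br)c1OC | intermediate
13 | lithium 4-[(2R)-1-(tert-butoxycarbonyl)piperidin-2-yl]-3,5-dimethoxy-2-(trimethylsilyl)phenolate | [Li+].CC(C)(C)OC(=O)N1CCCC[C@@H]1c1c(OC)cc([O-])c([Si](C)(C)C)c1OC | intermediate
14 | tert-butyl (2R)-2-[2,6-dimethoxy-4-(trifluoromethanesulfonyloxy)-3-(trimethylsilyl)phenyl]piperidine-1-carboxylate | CC(C)(C)OC(=O)N1CCCC[C@@H]1c1c(OC)cc(OS(=O)(=O)C(F)(F)F)c([Si](C)(C)C)c1OC | intermediate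
15 | 3-phenylpropiolic acid (3-phenylprop-2-ynoic acid) | OC(=O)C#Cc1ccccc1 | starting material
16 | tert-butyl (2R)-2-(3,4-didehydro-2,6-dimethoxyphenyl)piperidine-1-carboxylate (aryne) | CC(C)(C)OC(=O)N1CCCC[C@@H]1C1=C(OC)C#CC=C1OC | intermediate
17 | cesium 4-[(2R)-1-(tert-butoxycarbonyl)piperidin-2-yl]-3,5-dimethoxy-2-(3-phenylprop-2-ynoyl)phenolate | [Cs+].CC(C)(C)OC(=O)N1CCCC[C@@H]1c1c(OC)cc([O-])c(C(=O)C#Cc2ccccc2)c1OC | intermediate
18 | tert-butyl (2R)-2-(5,7-dimethoxy-4-oxo-2-phenyl-4H-chromen-6-yl)piperidine-1-carboxylate | CC(C)(C)OC(=O)N1CCCC[C@@H]1c1c(OC)cc2oc(-c3ccccc3)cc(=O)c2c1OC | intermediate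
19 | 5,7-dimethoxy-2-phenyl-6-[(2R)-piperidin-2-yl]-4H-chromen-4-one | N1CCCC[C@@H]1c1c(OC)cc2oc(-c3ccccc3)cc(=O)c2c1OC | intermediate
20 | (2R)-2-(5,7-dimethoxy-4-oxo-2-phenyl-4H-chromen-6-yl)-1-methylidenepiperidin-1-ium | C=[N+]1CCCC[C@@H]1c1c(OC)cc2oc(-c3ccccc3)cc(=O)c2c1OC | intermediate
21 | 5,7-dimethoxy-6-[(2R)-1-methylpiperidin-2-yl]-2-phenyl-4H-chromen-4-one | CN1CCCC[C@@H]1c1c(OC)cc2oc(-c3ccccc3)cc(=O)c2c1OC | intermediate
22 | 5,7-dihydroxy-6-[(2R)-1-methylpiperidin-2-yl]-2-phenyl-4H-chromen-4-one | CN1CCCC[C@@H]1c1c(O)cc2oc(-c3ccccc3)cc(=O)c2c1O | target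

**Step count and risks**

Total step count: 11. Longest linear sequence: 11 steps (1 to 22); the Grignard reagent 7 is made within step 4.

Steps most likely to fail:

1. Step 8. The aryl anion at the crowded C4a (next to a methoxy group buttressed by the piperidine) may be protonated before the acyl shift, giving the aryl ester; the phenoxide may close 5-exo to the aurone; or the acid may decarboxylate at 125 °C. The fallback leaves the aryne and forms the same ring C bonds stepwise, setting out from 11 and returning at 18. Silylation of 11 (i-Pr3SiCl, imidazole, DMF) would give tert-butyl (2R)-2-[3-bromo-2,6-dimethoxy-4-(triisopropylsilyloxy)phenyl]piperidine-1-carboxylate F1, whose bulky silyl group should not migrate to carbon. Bromine–lithium exchange (n-BuLi, THF, −78 °C) and acylation with N-methoxy-N-methyl-3-phenylprop-2-ynamide would give tert-butyl (2R)-2-[2,6-dimethoxy-3-(3-phenylprop-2-ynoyl)-4-(triisopropylsilyloxy)phenyl]piperidine-1-carboxylate F2. Bu4NF in THF (or KF with 18-crown-6 in DMF) would free the phenoxide, which should close 6-endo-dig to 18.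

2. Step 4. Magnesium may chelate an ortho methoxy group, eroding or inverting facial selectivity, and the chloroalkyl Grignard reagent may be lost by Wurtz-type self-coupling. The fallback sets out from 5 and returns at 9, bringing in the carbon chain by Barbier chemistry and closing the ring by metathesis. Zinc-mediated allylation of 5 with allyl bromide (Zn, In(OTf)3, THF, or Zn in HMPA; the two protocols are established to give opposite diastereomers, so the 1R adduct is reachable with the same auxiliary) would give (S)-N-{(1R)-1-[3-bromo-2,6-dimethoxy-4-(methoxymethoxy)phenyl]but-3-en-1-yl}-2-methylpropane-2-sulfinamide F3. N-Allylation (LiN(SiMe3)2, allyl bromide, DMF) would give (S)-N-{(1R)-1-[3-bromo-2,6-dimethoxy-4-(methoxymethoxy)phenyl]but-3-en-1-yl}-2-methyl-N-(prop-2-en-1-yl)propane-2-sulfinamide F4. Ring-closing metathesis with the second-generation Grubbs catalyst (CH2Cl2, 40 °C) would give (2R)-2-[3-bromo-2,6-dimethoxy-4-(methoxymethoxy)phenyl]-1-[(S)-2-methylpropane-2-sulfinyl]-1,2,3,6-tetrahydropyridine F5. Diimide reduction of the ring alkene (2-nitrobenzenesulfonylhydrazide, Et3N, CH2Cl2), which spares the aryl bromide, would lead to 9.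

3. Step 7. Silyl migration to the carbon flanked by two oxygen substituents may be incomplete, the aryllithium may be protonated (debrominated phenol), or Tf2O may be consumed by the carbamate or THF instead of the hindered phenoxide. The fallback sets out from 11 and returns at 14, with intermolecular C-silylation and triflation of an isolated phenol. Benzylation (BnBr, K2CO3, DMF) would give tert-butyl (2R)-2-[4-(benzyloxy)-3-bromo-2,6-dimethoxyphenyl]piperidine-1-carboxylate F6. Bromine–lithium exchange (n-BuLi, THF, −78 °C) and quenching with Me3SiCl would give tert-butyl (2R)-2-[4-(benzyloxy)-2,6-dimethoxy-3-(trimethylsilyl)phenyl]piperidine-1-carboxylate F7. Hydrogenolysis (H2, Pd/C, EtOAc) would give tert-butyl (2R)-2-[4-hydroxy-2,6-dimethoxy-3-(trimethylsilyl)phenyl]piperidine-1-carboxylate F8, and triflation (Tf2O, pyridine, CH2Cl2, 0 °C) would give 14.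

**Further compounds**

F1 | step 8 | tert-butyl (2R)-2-[3-bromo-2,6-dimethoxy-4-(triisopropylsilyloxy)phenyl]piperidine-1-carboxylate | CC(C)(C)OC(=O)N1CCCC[C@@H]1c1c(OC)cc(O[Si](C(C)C)(C(C)C)C(C)C)c(Br)c1OC
F2 | step 8 | tert-butyl (2R)-2-[2,6-dimethoxy-3-(3-phenylprop-2-ynoyl)-4-(triisopropylsilyloxy)phenyl]piperidine-1-carboxylate | CC(C)(C)OC(=O)N1CCCC[C@@H]1c1c(OC)cc(O[Si](C(C)C)(C(C)C)C(C)C)c(C(=O)C#Cc2ccccc2)c1OC
F3 | step 4 | (S)-N-{(1R)-1-[3-bromo-2,6-dimethoxy-4-(methoxymethoxy)phenyl]but-3-en-1-yl}-2-methylpropane-2-sulfinamide | CC(C)(C)[S@](=O)N[C@H](CC=C)c1c(OC)cc(OCOC)c(Br)c1OC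
F4 | step 4 | (S)-N-{(1R)-1-[3-bromo-2,6-dimethoxy-4-(methoxymethoxy)phenyl]but-3-en-1-yl}-2-methyl-N-(prop-2-en-1-yl)propane-2-sulfinamide | CC(C)(C)[S@](=O)N(CC=C)[C@H](CC=C)c1c(OC)cc(OCOC)c(Br)c1OC
F5 | step 4 | (2R)-2-[3-bromo-2,6-dimethoxy-4-(methoxymethoxy)phenyl]-1-[(S)-2-methylpropane-2-sulfinyl]-1,2,3,6-tetrahydropyridine | CC(C)(C)[S@](=O)N1CC=CC[C@@H]1c1c(OC)cc(OCOC)c(Br)c1OC
F6 | step 7 | tert-butyl (2R)-2-[4-(benzyloxy)-3-bromo-2,6-dimethoxyphenyl]piperidine-1-carboxylate | CC(C)(C)OC(=O)N1CCCC[C@@H]1c1c(OC)cc(OCc2ccccc2)c(Br)c1OC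
F7 | step 7 | tert-butyl (2R)-2-[4-(benzyloxy)-2,6-dimethoxy-3-(trimethylsilyl)phenyl]piperidine-1-carboxylate | CC(C)(C)OC(=O)N1CCCC[C@@H]1c1c(OC)cc(OCc2ccccc2)c([Si](C)(C)C)c1OC
F8 | step 7 | tert-butyl (2R)-2-[4-hydroxy-2,6-dimethoxy-3-(trimethylsilyl)phenyl]piperidine-1-carboxylate | CC(C)(C)OC(=O)N1CCCC[C@@H]1c1c(OC)cc(O)c([Si](C)(C)C)c1OC
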